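**Strategy.** The synthesis rests on disconnecting the C6–C7 bond between the spiro carbon and the gem-dimethyl carbon, which unravels ring B to a monocyclic, (Z)-γ-bisabolene-type triene acetate. The key step uses the pattern written into ring B: C8–Br beside C7Me2 on spiro C6, and the C11 carbinol 1,3 to the acetoxy carbon C1 of ring A. A bromonium ion on C7=C8 is opened by C6 of the exocyclic C6=C11 alkene and the C1 acetate traps the C11 cation, so one operation closes ring B and sets C6, C8 and C11. The precursor is a cyclohexyl acetate with the ring-A bromochloride and a Z tetrasubstituted alkene bearing the homoprenyl chain.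

Key step: step 10

Remark on numbering: spiro[5.5]undecane numbering is used for all intermediates (ring A = C1–C6, ring B = C6–C11; C1 carries OAc, C3 carries Me and Cl, C4 carries Br, C6 is the spiro carbon, C7 is CMe2, C8 carries Br, C11 carries Me and OH). On this numbering the target is (1R,3S,4S,6R,8R,11R).

Remark on design: ring A is assembled from an acyclic β-keto ester, so the Z geometry of the C6=C11 enol triflate is fixed by chelation before the ring exists. C1 never passes through a ketone, which would place the C3 chloride β to a carbonyl and invite loss of HCl. A cyclic 1,3-diketone is avoided because its O-sulfonylation would favour the endocyclic enol. The side chain is joined only after the ring-A alkene has been halogenated.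

Assumption: (+)-Ipc2BOMe, the reagent derived from (−)-α-pinene, delivers the methallyl group to the Re face of the aldehyde, as is usual for Ipc-controlled allylboration.

**Step 1**
Reactants: 1 ethyl 2-acetylpent-4-enoate (ethyl 2-allylacetoacetate)
Product: 2 ethyl (2Z)-2-(prop-2-en-1-yl)-3-(trifluoromethanesulfonyloxy)but-2-enoate
Conditions: Tf2O, sat. aq. LiOH, toluene, 5 °C
Reagents that add atoms: trifluoromethanesulfonic anhydride, O=S(=O)(OS(=O)(=O)C(F)(F)F)C(F)(F)F
Why: O-triflation of a β-keto ester enolate, in which the lithium enolate is a chelate with both oxygens on one side, so the triflate should form cis to the ester (Z), the geometry that later places the side chain cis to C1.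

**Step 2**
Reactants: 2 ethyl (2Z)-2-(prop-2-en-1-yl)-3-(trifluoromethanesulfonyloxy)but-2-enoate
Product: 3 (2Z)-3-(hydroxymethyl)hexa-2,5-dien-2-yl trifluoromethanesulfonate
Conditions: i-Bu2AlH (2.2 equiv), CH2Cl2, −78 °C; aq. potassium sodium tartrate
Reagents that add atoms: none
Why: 1,2-reduction of a conjugated ester to the allylic alcohol with i-Bu2AlH, which should leave the enol triflate and the alkene geometry untouched.

**Step 3**
Reactants: 3 (2Z)-3-(hydroxymethyl)hexa-2,5-dien-2-yl trifluoromethanesulfonate
Product: 4 (2Z)-3-formylhexa-2,5-dien-2-yl trifluoromethanesulfonate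
Conditions: Dess–Martin periodinane, NaHCO3, CH2Cl2, 0 °C → rt
Reagents that add atoms: none
Why: Dess–Martin oxidation of a primary allylic alcohol to the enal under buffered, non-nucleophilic conditions, so the Z geometry should be kept.

**Step 4**
Reactants: 4 (2Z)-3-formylhexa-2,5-dien-2-yl trifluoromethanesulfonate
Product: 5 (2Z,4R)-4-hydroxy-6-methyl-3-(prop-2-en-1-yl)hepta-2,6-dien-2-yl trifluoromethanesulfonate
Conditions: (+)-Ipc2BOMe, methallylmagnesium chloride, Et2O, −78 °C → rt; then 4, −78 °C; pH 7 buffer, MeOH, 30% H2O2, 0 °C
Reagents that add atoms: methallylmagnesium chloride (2-methylprop-2-en-1-ylmagnesium chloride), CC(=C)C[Mg]Cl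
Why: Brown asymmetric methallylboration through a closed six-membered chair transition state, in which the isopinocampheyl groups send the methallyl group to the Re face of the aldehyde and so set the carbinol carbon (C1 of the target, C4 of 5) as R by 1,2-addition.

**Step 5**
Reactants: 5 (2Z,4R)-4-hydroxy-6-methyl-3-(prop-2-en-1-yl)hepta-2,6-dien-2-yl trifluoromethanesulfonate
Product: 6 (1Z)-1-[(2R)-2-hydroxy-4-methylcyclohex-4-en-1-ylidene]ethyl trifluoromethanesulfonate
Conditions: second-generation Grubbs catalyst (H2IMes)(PCy3)Cl2Ru=CHPh (3 mol%), CH2Cl2 (0.01 M), 40 °C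
Reagents that add atoms: none
Why: ring-closing metathesis of the monosubstituted and the 1,1-disubstituted alkene closes ring A with the trisubstituted C3=C4 bond, while the tetrasubstituted, electron-poor enol triflate alkene should not take part and C1 is untouched.

**Step 6**
Reactants: 6 (1Z)-1-[(2R)-2-hydroxy-4-methylcyclohex-4-en-1-ylidene]ethyl trifluoromethanesulfonate
Product: 7 (1Z)-1-[(2R,4S,5S)-5-bromo-4-chloro-2-hydroxy-4-methylcyclohexylidene]ethyl trifluoromethanesulfonate
Conditions: NBS, ClTi(OiPr)3, CH2Cl2/hexanes, −20 °C, dark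
Reagents that add atoms: N-bromosuccinimide, O=C1CCC(=O)N1Br; chlorotitanium triisopropoxide, CC(C)O[Ti](Cl)(OC(C)C)OC(C)C
Why: anti bromochlorination of a trisubstituted alkene with chloride delivered from a titanium alkoxide, in which the C1 oxygen, held pseudoaxial by allylic 1,3-strain against the Z triflate and bound to titanium, should keep Br+ on the far face and pass chloride to the tertiary carbon C3 on its own face (Markovnikov, trans-diaxial opening), so that C3 and C4 are set as 3S,4S with Cl cis to the C1 oxygen, while the electron-poor enol triflate alkene stays out and any C3/C4 diastereomer is removed by chromatography.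

**Step 7**
Reactants: 8 5-bromo-2-methylpent-2-ene
Product: 9 (4-methylpent-3-en-1-yl)zinc bromide (THF solution)
Conditions: Zn dust (activated with BrCH2CH2Br, Me3SiCl), LiCl, THF, 50 °C; solution decanted from excess zinc
Reagents that add atoms: zinc, [Zn]
Why: direct insertion of LiCl-activated zinc into a primary alkyl bromide gives the alkylzinc halide, and removing the metal before use protects the vicinal dihalide of the coupling partner from reductive elimination.

**Step 8**
Reactants: 7 (1Z)-1-[(2R,4S,5S)-5-bromo-4-chloro-2-hydroxy-4-methylcyclohexylidene]ethyl trifluoromethanesulfonate; 9 (4-methylpent-3-en-1-yl)zinc bromide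
Product: 10 (1R,2Z,4S,5S)-4-bromo-5-chloro-5-methyl-2-(6-methylhept-5-en-2-ylidene)cyclohexan-1-ol
Conditions: Pd(dppf)Cl2 (5 mol%), 9 (3 equiv), THF, 25 °C
Reagents that add atoms: none
Why: Negishi cross-coupling of an enol triflate with a primary alkylzinc halide, which should proceed with retention of alkene geometry because palladium inserts only into the C–OTf bond and not into the unactivated secondary bromide or tertiary chloride, the wide-bite-angle diphosphine favours reductive elimination over β-hydride elimination, and the free hydroxyl is tolerated by the alkylzinc halide.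

**Step 9**
Reactants: 10 (1R,2Z,4S,5S)-4-bromo-5-chloro-5-methyl-2-(6-methylhept-5-en-2-ylidene)cyclohexan-1-ol
Product: 11 (1R,2Z,4S,5S)-4-bromo-5-chloro-5-methyl-2-(6-methylhept-5-en-2-ylidene)cyclohexyl acetate
Conditions: Ac2O, pyridine, DMAP (cat.), CH2Cl2, 0 °C → rt
Reagents that add atoms: acetic anhydride, CC(=O)OC(C)=O
Why: DMAP-catalysed acylation of the secondary alcohol, with retention at C1 because the C–O bond is not broken.

**Step 10**
Reactants: 11 (1R,2Z,4S,5S)-4-bromo-5-chloro-5-methyl-2-(6-methylhept-5-en-2-ylidene)cyclohexyl acetate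
Product: 13 (1R,3S,4S,6R,8R,11R)-4,8-dibromo-3-chloro-11-hydroxy-3,7,7,11-tetramethylspiro[5.5]undecan-1-yl acetate (target), via bridged 2-methyl-1,3-dioxan-2-ylium ion 12 (not isolated)
Conditions: Et2SBr·SbCl5Br (1.1 equiv), MeNO2, −25 °C, 10 min; then H2O, aq. NaHCO3/Na2SO3, 0 °C
Reagents that add atoms: bromodiethylsulfonium bromopentachloroantimonate, CC[S+](Br)CC.Cl[Sb-](Cl)(Cl)(Cl)(Cl)Br; water, O
Why: Proposed new method: the sulfonium salt passes Br+ to the exposed C7=C8 alkene, C6 of the C6=C11 alkene opens the bromonium ion at its tertiary carbon C7, and the carbonyl oxygen of the C1 acetate takes up the developing C11 cation to give dioxanylium ion 12, which water opens at the acyl carbon to leave the C11 alcohol and the C1 acetate; the closest known reactions are bromonium-initiated cation–olefin cyclisations of 1,5-dienes and polyenes with bromodiethylsulfonium salts and the trapping of cations by neighbouring acyloxy or carbonate groups (Woodward–Prévost-type acyloxonium ions). Ring B closes in a chair, 6-endo-trig with respect to C6=C11 and with endo opening of the bromonium ion, and the transient dioxanylium ring forms by six-membered attack of oxygen on C11. C8 is set by the chair with bromine equatorial, and the Z geometry puts C1 axial and C5 equatorial on the new ring, which ties C6 to C8. C11 is set by the tether, since the acetate reaches the cation only from the side of C1, the equivalent of anti addition of C7 and oxygen across the alkene. The step needs C7 to add to the alkene face opposite the C1 acetoxy group and needs Br+ to choose the prenyl alkene: allylic 1,3-strain with C10 of the Z chain turns the C1–O bond out of the alkene plane so that the acetoxy group screens one face and assists from it, the C6=C11 alkene is crowded and made electron-poorer by the allylic acetoxy group, and the C–Br and C–Cl bonds of ring A should not react.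

**Compound list**

1 | ethyl 2-acetylpent-4-enoate (ethyl 2-allylacetoacetate) | CCOC(=O)C(CC=C)C(C)=O | starting material
2 | ethyl (2Z)-2-(prop-2-en-1-yl)-3-(trifluoromethanesulfonyloxy)but-2-enoate | CCOC(=O)/C(CC=C)=C(/C)OS(=O)(=O)C(F)(F)F | intermediate
3 | (2Z)-3-(hydroxymethyl)hexa-2,5-dien-2-yl trifluoromethanesulfonate | OC/C(CC=C)=C(/C)OS(=O)(=O)C(F)(F)F | intermediate
4 | (2Z)-3-formylhexa-2,5-dien-2-yl trifluoromethanesulfonate | O=C/C(CC=C)=C(/C)OS(=O)(=O)C(F)(F)F | intermediate
5 | (2Z,4R)-4-hydroxy-6-methyl-3-(prop-2-en-1-yl)hepta-2,6-dien-2-yl trifluoromethanesulfonate | CC(=C)C[C@@H](O)/C(CC=C)=C(/C)OS(=O)(=O)C(F)(F)F | intermediate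
6 | (1Z)-1-[(2R)-2-hydroxy-4-methylcyclohex-4-en-1-ylidene]ethyl trifluoromethanesulfonate | O[C@@H]1CC(C)=CC/C1=C(\C)OS(=O)(=O)C(F)(F)F | intermediate
7 | (1Z)-1-[(2R,4S,5S)-5-bromo-4-chloro-2-hydroxy-4-methylcyclohexylidene]ethyl trifluoromethanesulfonate | O[C@@H]1C[C@](C)(Cl)[C@@H](Br)C/C1=C(\C)OS(=O)(=O)C(F)(F)F | intermediate
8 | 5-bromo-2-methylpent-2-ene | CC(C)=CCCBr | starting material
9 | (4-methylpent-3-en-1-yl)zinc bromide | CC(C)=CCC[Zn]Br | intermediate
10 | (1R,2Z,4S,5S)-4-bromo-5-chloro-5-methyl-2-(6-methylhept-5-en-2-ylidene)cyclohexan-1-ol | O[C@@H]1C[C@](C)(Cl)[C@@H](Br)C/C1=C(\C)CCC=C(C)C | intermediate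
11 | (1R,2Z,4S,5S)-4-bromo-5-chloro-5-methyl-2-(6-methylhept-5-en-2-ylidene)cyclohexyl acetate | CC(=O)O[C@@H]1C[C@](C)(Cl)[C@@H](Br)C/C1=C(\C)CCC=C(C)C | intermediate
12 | 2-methyl-1,3-dioxan-2-ylium ion bridging the C1 and C11 oxygens of the (1R,3S,4S,6R,8R,11R)-4,8-dibromo-3-chloro-3,7,7,11-tetramethylspiro[5.5]undecane core, bromopentachloroantimonate salt | CC(=[O+]3)O[C@@H]1C[C@](C)(Cl)[C@@H](Br)C[C@@]12C(C)(C)[C@H](Br)CC[C@]23C.Cl[Sb-](Cl)(Cl)(Cl)(Cl)Br | intermediate
13 | (1R,3S,4S,6R,8R,11R)-4,8-dibromo-3-chloro-11-hydroxy-3,7,7,11-tetramethylspiro[5.5]undecan-1-yl acetate | CC(=O)O[C@@H]1C[C@](C)(Cl)[C@@H](Br)C[C@@]12C(C)(C)[C@H](Br)CC[C@@]2(C)O | target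

**Step count.** Total steps: 10. Longest linear sequence: 9 steps (1 → 13 through steps 1–6 and 8–10; step 7 is a one-step branch).

**Steps most likely to fail**

1. Step 10 (carries the label). The C11 cation may lose a proton or rearrange before the acetate closes on it, or the dioxanylium ion may open toward the tertiary acetate. The C7 carbon may also add to the acetoxy-bearing face of the alkene, which this fallback does not correct. The fallback uses a stronger, irreversible trap of a known kind and sets out from alcohol 10. Boc2O and DMAP in MeCN should convert it into tert-butyl (1R,2Z,4S,5S)-4-bromo-5-chloro-5-methyl-2-(6-methylhept-5-en-2-ylidene)cyclohexyl carbonate F1. Et2SBr·SbCl5Br in MeNO2 at −25 °C should then give, by carbonate-terminated bromonium cyclisation with loss of the tert-butyl group, the spirocyclic cyclic carbonate F2. K2CO3 in MeOH at 0 °C should cleave this to the 1,11-diol F3, and Ac2O in pyridine without DMAP should acetylate only the secondary C1 hydroxyl. The fallback comes back to the route at 13.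

2. Step 6. Chloride may open the bromonium ion mainly on the face away from the C1 oxygen, through the half-chair with equatorial oxygen, so that the C3/C4 diastereomer with Cl trans to oxygen predominates. If the two faces are used about equally, the diastereomers are simply separated. If the preference is reversed, the fallback uses it instead of opposing it and sets out from aldehyde 4. Methallylboration with the reagent from (−)-Ipc2BOMe should give the (2Z,4S)-alcohol F4. Ring-closing metathesis should give the (2S)-cyclohexenol triflate F5, and bromochlorination under the conditions of step 6 should then give the (2S,4S,5S)-bromochloride F6, which has the correct C3 and C4. Negishi coupling with 9 should give the (1S,2Z,4S,5S)-alcohol F7. Mitsunobu esterification (PPh3, DIAD, AcOH, THF, 0 °C) should install the acetate with inversion at C1, and the fallback comes back to the route at 11.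

3. Step 8. The vicinal bromochloride may be lost by reductive elimination caused by traces of zinc metal or by zerovalent palladium, or slow transmetalation at the crowded alkenylpalladium may lead to protodetriflation. The fallback transfers the side chain from boron and sets out from 7. Hydroboration of 4-methylpenta-1,3-diene with 9-BBN-H in THF should give 9-(4-methylpent-3-en-1-yl)-9-borabicyclo[3.3.1]nonane F8. B-alkyl Suzuki–Miyaura coupling of F8 with 7 (Pd(dppf)Cl2, aq. K3PO4, THF/DMF, rt) should then give the coupled alcohol, and the fallback comes back to the route at 10.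

**Further compounds**

F1 | step 10 | tert-butyl (1R,2Z,4S,5S)-4-bromo-5-chloro-5-methyl-2-(6-methylhept-5-en-2-ylidene)cyclohexyl carbonate | CC(C)(C)OC(=O)O[C@@H]1C[C@](C)(Cl)[C@@H](Br)C/C1=C(\C)CCC=C(C)C
F2 | step 10 | (1R,3S,4S,6R,8R,11R)-4,8-dibromo-3-chloro-3,7,7,11-tetramethylspiro[5.5]undecane-1,11-diyl carbonate (cyclic) | O=C3O[C@@H]1C[C@](C)(Cl)[C@@H](Br)C[C@@]12C(C)(C)[C@H](Br)CC[C@@]2(C)O3
F3 | step 10 | (1R,3S,4S,6R,8R,11R)-4,8-dibromo-3-chloro-3,7,7,11-tetramethylspiro[5.5]undecane-1,11-diol | O[C@@H]1C[C@](C)(Cl)[C@@H](Br)C[C@@]12C(C)(C)[C@H](Br)CC[C@@]2(C)O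
F4 | step 6 | (2Z,4S)-4-hydroxy-6-methyl-3-(prop-2-en-1-yl)hepta-2,6-dien-2-yl trifluoromethanesulfonate | CC(=C)C[C@H](O)/C(CC=C)=C(/C)OS(=O)(=O)C(F)(F)F
F5 | step 6 | (1Z)-1-[(2S)-2-hydroxy-4-methylcyclohex-4-en-1-ylidene]ethyl trifluoromethanesulfonate | O[C@H]1CC(C)=CC/C1=C(\C)OS(=O)(=O)C(F)(F)F
F6 | step 6 | (1Z)-1-[(2S,4S,5S)-5-bromo-4-chloro-2-hydroxy-4-methylcyclohexylidene]ethyl trifluoromethanesulfonate | O[C@H]1C[C@](C)(Cl)[C@@H](Br)C/C1=C(\C)OS(=O)(=O)C(F)(F)F
F7 | step 6 | (1S,2Z,4S,5S)-4-bromo-5-chloro-5-methyl-2-(6-methylhept-5-en-2-ylidene)cyclohexan-1-ol | O[C@H]1C[C@](C)(Cl)[C@@H](Br)C/C1=C(\C)CCC=C(C)C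
F8 | step 8 | 9-(4-methylpent-3-en-1-yl)-9-borabicyclo[3.3.1]nonane | CC(C)=CCCB1C2CCCC1CCC2
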